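Green held 0.0800 M of reagent beyond its substrate, and I called this difference, c(reagent) − c(substrate), the reagent margin: the free reagent left at full conversion if each substrate takes one reagent with it. Violet's margin was 0.400 M. Substrate, charged below reagent in each flask, was the limiting reagent on paper.

| flask | substrate | reagent | initiator | radical scavenger | remark | time |
|---|---|---|---|---|---|---|
| birch | 0.25 M | 0.45 M | 25 mM | 0.12 mM | run made earlier |  |
| ash | 0.25 M | 0.80 M | 25 mM | 0.12 mM | run made earlier |  |
| violet | 0.25 M | 0.650 M | 25 mM | 0.12 mM |  | 12 min |
| green | 0.25 M | 0.330 M | 25 mM | 0.12 mM |  | 12 min |

- birch (time / min: substrate / %, product / %): 1.00: 91.1, 9.2; 2.00: 76.6, 23.1; 5.00: 48.1, 54.7; 12.0: 9.8, 90.1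
- ash (time / min: substrate / %, product / %): 1.50: 70.4, 29.1; 4.00: 20.4, 78.1; 8.00: 0, 98.1; 12.0: 0, 100.5

(scatter of a reading: 1 percentage point)

* part of the substrate that has reacted at the end, violet
* part of the substrate that has reacted at the end, green
* what raising the concentration of reagent from its lowest to its highest value here does to the part of the substrate that has reacted (changes below 5 percentage points count as none) (it falls / it rises / no change)



I read this ladder of times from the substrate readings, taking the decay time as the time to fall by a factor e.

| Rung | Time | The flask on this rung |
|---|---|---|
| start-up delay, ash | 0.792 min | chains held back, I supposed, by radical scavenger |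
| decay time, ash | 2.02 min | margin 0.550 M |
| decay time, birch | 4.86 min | margin 0.200 M |
| the run, violet and green | 12 min | stopped after 2.47 birch decay times |

The decay time was longer in birch than in ash, and birch's margin was smaller than ash's. Violet's margin lay above birch's and green's below it, so I expected violet to finish within the run and green to stop short of it.

The forecast gave 98.5% for violet and 69% for green, and its answer on raising the reagent was "it rises", on the reading “That gives an order in reagent of about 1.8, close to two”.

The flasks gave 100% for violet and 69.5% for green, and the answer on raising the reagent was "it rises", with a change of 30 percentage points.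

    first chain carrier + radical scavenger → ended chains B (k = 2.42 × 10⁶ M⁻¹ s⁻¹)
    initiator → 2 initiating radical (k = 9.94 × 10⁻⁵ s⁻¹)
    reagent + first chain carrier → product + second chain carrier (k = 1690 M⁻¹ s⁻¹)
    substrate + second chain carrier → by-product + first chain carrier (k = 11400 M⁻¹ s⁻¹)
    substrate + initiating radical → capped initiator + first chain carrier (k = 11800 M⁻¹ s⁻¹)
    2 first chain carrier → ended chains A (k = 3.00 × 10⁶ M⁻¹ s⁻¹)
    reagent + by-product ⇌ idle adduct, settled at all times (K = 12.0 M⁻¹)

The difference in reagent is the main reason for violet's gap to green: without it, violet's 100% becomes 69.5%. Idle adduct also binds reagent, so violet's margin less its 0.180 M of idle adduct leaves 33.8% of its charge free at 12.0 min. A neighbouring flask, green with 0.062 M of substrate, has green's margin raised to 0.268 M; it reacts 100% of its substrate, and less 0.0446 M of idle adduct that margin leaves 67.7% of its reagent free.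

The numbers in the tables were generated by integration for an exercise; scatter was added.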